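## The problem

The target **13** is a flavone: a benzo ring A fused to a 4-pyranone ring C, with the aryl ring B attached through the C2–C1' bond. It has no stereocenter, so nothing has to be controlled in space and the whole difficulty is positional. Ring A carries oxygen at C5, C7 and C8, and the single methyl ether must sit at C8 and not at C6. The classical closure of ring C through a ring A phenol does not decide this, because a phloroglucinol-type ketone offers two ortho hydroxyls, and acid interconverts the 8-methoxy and 6-methoxy series by ring opening and reclosure (Wessely–Moser rearrangement). Of the six oxygen substituents, three (C5, C7, C2') end as free phenols and three (C8, C4', C5') as methyl ethers. The protecting groups must therefore come off without touching aryl methyl ethers, after surviving organolithium bases, an acid chloride and hot carbonate. A free 2'-hydroxyl on ring B would lie within reach of the diketone carbon that becomes C4, so an open-chain 1,3-diketone with that phenol free could close a pyranone from the wrong side. The diketone is also open to retro-Claisen cleavage by hydroxide. The enabling feature is that O1 is bonded to C8a, and C8a lies between C4a, which carries the acyl carbon, and C8, which carries the methoxy group. As a C–H it is flanked by a carboxylate and a methoxy group, so it can be metalated and brominated selectively, and an enol oxygen can then be joined to it as the last ring-forming event.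

## Retrosynthesis

Flavone numbering is used for ring atoms throughout (O1, C2, C3, C4, C4a, C5–C8, C8a; ring B C1'–C6').

**13 ⇒ 12 (three O–isopropyl bonds).** The phenols at C5, C7 and C2' are masked as isopropyl ethers in **12**. Benzyl ethers would be exposed to benzylic deprotonation in the metalation step. Methoxymethyl ethers would be strong rival directing groups and would not tolerate acid chloride formation. Methyl ethers could not be told apart from the three that must stay. Isopropyl ethers are poor directing groups, inert to bases and copper, and are cleaved by BCl3 while methyl ethers remain. The forward step must cleave three secondary alkyl ethers and no methyl ether.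

**12 ⇒ 11 (O1–C8a).** Cutting O1–C8a opens ring C to the 1-(2-bromoaryl)-1,3-diketone **11**. Cutting O1–C2 instead (cyclodehydration of a 2-hydroxyaryl diketone) would need a free phenol on ring A and would bring back the C6/C8 question. Cutting C2–C1' would need a 2-halochromone whose ring A raises the same question. With the O1–C8a cut no ring A phenol is ever free, and ring A regiochemistry is reduced to the position of one bromine atom. The forward reaction is a copper-catalysed intramolecular O-arylation of the diketonate, which must deliver oxygen rather than carbon to C8a.

**11 ⇒ 6 + 8 (C3–C4).** The bond between the methylene carbon and the ring A carbonyl is cut, giving acid **6** (used as its chloride **9**) and methyl ketone **8** (used as its lithium enolate **10**). The other cut, C2–C3, would need a ring A methyl ketone and a ring B acid derivative, two further functional group changes; it is kept in reserve. The forward reaction is a Claisen-type C-acylation of an enolate by a doubly ortho-substituted acid chloride.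

**6 ⇒ 4 (C8a–Br).** The bromine is removed to give acid **4**. In **4** the only C–H ortho to the carboxylate is the future C8a, and it is also ortho to the methoxy group. The other ring C–H lies between two isopropoxy groups. Electrophilic bromination would attack that second position, so the C–Br bond must be made through the dilithio species **5** by carboxylate-directed metalation.

**4 ⇒ 2 ⇒ 1 (C8–OMe, then O-alkyl bonds).** The methoxy group of **4** is traced to the bromine of ester **2** by copper-mediated methoxylation, passing through methyl ester **3** in the same flask. **2** is the per-isopropylated form of **1**, in which the bromine already marks the future C8.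

**8 ⇒ 7 (O–isopropyl).** Ketone **8** is the isopropyl ether of acetophenone **7**, which already holds the complete ring B oxygen pattern.

## Roads not taken

Alternative 1: The cut is C2–C1', made after ring B has been tied to C3 through an ester. In 3,4-dimethoxyphenyl 5,7-bis(benzyloxy)-8-methoxy-4-oxo-4H-chromene-3-carboxylate A2, Pd(OAc)2 with AgOAc as oxidant would join the chromone C2–H to the aryl C–H ortho to the ester oxygen. This would give the bridged lactone A1.

- Merits: neither partner needs a halogen or metal handle. The tether places the new bond ortho to the future 2'-oxygen, which is released as the phenol when the lactone is opened and the C3 carboxyl is lost.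
- Weak points: two C–H bonds are ortho to the ester oxygen and only one gives the 4',5' pattern. Sterics favour the right one but nothing enforces it. C2 of A2 is the β-carbon of a doubly activated vinylogous ester and is open to nucleophilic ring opening under hot acetate conditions. The benzylic C–H bonds are exposed to an oxidising palladium and silver system. Three operations follow the key step (lactone opening, decarboxylation, hydrogenolysis).
- Comparison: the ring A half of A2 still has to be made with the methoxy group at C8 rather than C6, which this route does not address. It equals the chosen plan in needing no pre-functionalised ring B. The chosen plan answers the ring A question, uses catalytic copper with no stoichiometric silver, and has a shorter end-game.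

Alternative 2: Ring B is not brought in but built. The terminal alkyne of 5,7-bis(benzyloxy)-2-ethynyl-8-methoxy-4H-chromen-4-one A4 would combine with the carbene complex pentacarbonyl[methoxy(1-methoxyethenyl)carbene]chromium A5 and one of its CO ligands in a Dötz benzannulation. The alkyne carbons become C1' and C6', the carbene carbon C5', the vinyl carbons C4' and C3', and CO becomes C2' with its hydroxyl. The product is the 2'-phenol A3.

- Merits: three C–C bonds and a ring form in one step, the 2'-hydroxyl appears free, and the 4',5'-dimethoxy pattern follows from the mechanism. In bond-forming power this step exceeds the chosen key step, which makes one C–O bond.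
- Weak points: chromium is stoichiometric. A5 is an α-alkoxyvinyl carbene complex and is less robust than simple alkenyl analogues. The alkyne of A4 is conjugated to the pyranone and therefore electron-poor, a class for which benzannulation competes less well with other insertion pathways. A4 is also a Michael acceptor.
- Comparison: ring A of A4 again has to be made with the C8 regiochemistry settled elsewhere. The chosen plan offers catalytic copper, two catalogue aromatic building blocks, and a built-in answer to the C6/C8 question.

Alternative 3: Ring A is built last by cutting C4a–C5. Heating 3-isopropoxy-4-methoxy-4-[6-(2-isopropoxy-4,5-dimethoxyphenyl)-4-oxo-4H-pyran-2-yl]cyclobut-2-en-1-one A7 would open the four-membered ring to a dienylketene. Its ketene carbon would bond to the pyranone CH in a six-electron electrocyclisation, and tautomerisation would give the 5-phenol A6.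

- Merits: the ring A pattern (5-OH, 6-H, 7-OR, 8-OMe) is written into the cyclobutenone atom by atom. In regiochemical certainty this is at least as good as the directed metalation of the chosen plan. The 5-hydroxyl is delivered free.
- Weak points: A7 needs a nucleophilic 6-metalated 2-aryl-4-pyranone, an uncommon reagent. The four-membered precursor carries one oxygen more than ring A needs, and it must be removed on the way. The closure uses the C=C bond of an electron-poor pyranone rather than a simple alkene or arene. Two isopropyl ethers still have to be cleaved from A6.
- Comparison: the chosen plan reaches the same certainty about C8 with fewer steps, each of a known reaction class, and pays for it with one metalation whose site selectivity has to hold.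

Key step: step 6

Remark: compounds **1** and **7** are taken as catalogue compounds. **11** is drawn as the diketone although it should exist largely as its chelated enol, which does not change the chemistry.

## Steps

Step 1
Reactants: 1 5-bromo-2,4-dihydroxybenzoic acid
Product: 2 isopropyl 5-bromo-2,4-diisopropoxybenzoate
Conditions: 2-bromopropane (5 equiv), K2CO3 (5 equiv), DMF, 80 °C
Reagents that add atoms: 2-bromopropane, CC(C)Br
Why: Williamson alkylation of both phenoxides and the carboxylate in one operation; excess secondary bromide offsets its loss by elimination, and the bromine already sits at the future C8.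

Step 2
Reactants: 2 isopropyl 5-bromo-2,4-diisopropoxybenzoate
Product: 4 2,4-diisopropoxy-5-methoxybenzoic acid, via methyl 2,4-diisopropoxy-5-methoxybenzoate 3 (not isolated)
Conditions: NaOMe (6 equiv), CuI (20 mol %), DMF/MeOH, 110 °C; then aq NaOH, 90 °C; aq HCl
Reagents that add atoms: sodium methoxide, [Na+].[O-]C; sodium hydroxide, [Na+].[OH-]
Why: Ullmann-type copper-catalysed methoxylation of an aryl bromide, a standard way to turn bromo-alkoxyarenes into methoxy-alkoxyarenes; methoxide also exchanges the ester to 3, which is saponified in the same flask, while the isopropyl aryl ethers are inert to both bases.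

Step 3
Reactants: 4 2,4-diisopropoxy-5-methoxybenzoic acid
Product: 6 2-bromo-4,6-diisopropoxy-3-methoxybenzoic acid, via lithium 2-lithio-4,6-diisopropoxy-3-methoxybenzoate 5 (not isolated)
Conditions: s-BuLi (2.2 equiv), TMEDA (2.2 equiv), THF, −78 °C; then BrCCl2CCl2Br, −78 °C to rt; aq HCl
Reagents that add atoms: 1,2-dibromo-1,1,2,2-tetrachloroethane, BrC(Cl)(Cl)C(Cl)(Cl)Br
Why: Directed ortho-metalation of an unprotected benzoic acid: the lithium carboxylate and the methoxy group both direct to the one C–H between them (C6 of 4, the future C8a), whereas the C–H between the two bulky, weakly coordinating isopropoxy groups normally needs far more forcing conditions; the aryllithium then takes bromine from the polyhalide.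

Step 4
Reactants: 7 1-(2-hydroxy-4,5-dimethoxyphenyl)ethan-1-one
Product: 8 1-(2-isopropoxy-4,5-dimethoxyphenyl)ethan-1-one
Conditions: 2-bromopropane (3 equiv), K2CO3 (3 equiv), DMF, 80 °C
Reagents that add atoms: 2-bromopropane, CC(C)Br
Why: Williamson alkylation of the chelated phenol; capping this oxygen prevents it from closing a pyranone from the ring B side later.

Step 5
Reactants: 6 2-bromo-4,6-diisopropoxy-3-methoxybenzoic acid; 8 1-(2-isopropoxy-4,5-dimethoxyphenyl)ethan-1-one
Product: 11 1-(2-bromo-4,6-diisopropoxy-3-methoxyphenyl)-3-(2-isopropoxy-4,5-dimethoxyphenyl)propane-1,3-dione, via 2-bromo-4,6-diisopropoxy-3-methoxybenzoyl chloride 9 (not isolated), via lithium 1-(2-isopropoxy-4,5-dimethoxyphenyl)ethen-1-olate 10 (not isolated)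
Conditions: 6, (COCl)2, DMF (cat.), CH2Cl2, 0 °C to rt, evaporate; 8 (2 equiv), LiN(SiMe3)2 (2.1 equiv), THF, −78 °C, then crude 9, −78 to 0 °C; aq NH4Cl
Reagents that add atoms: none
Why: Claisen-type C-acylation of a lithium enolate by an acid chloride, the standard route to unsymmetrical 1,3-diaryl-1,3-diketones; the second equivalent of enolate takes the acidic proton of the product so that acylation is not stopped by proton transfer, and the lithium counter-ion in THF at low temperature favours C- over O-acylation.

Step 6
Reactants: 11 1-(2-bromo-4,6-diisopropoxy-3-methoxyphenyl)-3-(2-isopropoxy-4,5-dimethoxyphenyl)propane-1,3-dione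
Product: 12 5,7-diisopropoxy-2-(2-isopropoxy-4,5-dimethoxyphenyl)-8-methoxy-4H-chromen-4-one
Conditions: CuI (10 mol %), K2CO3 (2 equiv), DMF (degassed), 110 °C, argon
Reagents that add atoms: none
Why: Carbonate converts 11 into its diketonate, which binds monovalent copper and acts as its own β-diketonate ligand, a ligand class known to accelerate Ullmann ether formation. Rotation about the C3–C4 bond turns the oxygen on the ring B side towards C8a; copper held by that oxygen inserts into the C8a–Br bond to give a seven-membered trivalent copper aryl enolate, and C–O reductive elimination forms O1–C8a and returns monovalent copper. The closest known reaction type is the CuI-catalysed intramolecular O-arylation of 1-(2-haloaryl)-1,3-diketones to chromones and flavones, an extension of the benzofuran synthesis from 2-haloaryl ketones. Ring C closes as a six-membered ring at an sp2 carbon with the departing C8a–Br bond outside the ring (6-exo-trig in the usual ring-closure notation), directly at the flavone oxidation level. No stereocenter is formed. The step needs O- rather than C-arylation and a single site of closure: attack by C3 or by the C4 oxygen would make a four-membered ring, only one halogen is present, and no phenol competes because all three phenolic oxygens are isopropyl ethers. The ortho acyl group activates the C8a–Br bond, and the two isopropoxy groups are meta to C8a and do not deactivate it by resonance.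

Step 7
Reactants: 12 5,7-diisopropoxy-2-(2-isopropoxy-4,5-dimethoxyphenyl)-8-methoxy-4H-chromen-4-one
Product: 13 5,7-dihydroxy-2-(2-hydroxy-4,5-dimethoxyphenyl)-8-methoxy-4H-chromen-4-one
Conditions: BCl3 (9 equiv, 1 M in CH2Cl2), CH2Cl2, −78 to 0 °C; then H2O
Reagents that add atoms: none
Why: Lewis acid dealkylation: BCl3 coordinates the ether oxygens and chloride removes the secondary isopropyl groups far faster than primary methyl groups, so the three isopropyl ethers (the carbonyl-chelated C5 ether first) should fall while the methyl ethers at C8, C4' and C5', none of which is chelated to the carbonyl, remain; the low temperature and absence of protic acid avoid the Wessely–Moser rearrangement.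

## Compound list

1 | 5-bromo-2,4-dihydroxybenzoic acid | OC(=O)c1cc(Br)c(O)cc1O | starting material
2 | isopropyl 5-bromo-2,4-diisopropoxybenzoate | CC(C)OC(=O)c1cc(Br)c(OC(C)C)cc1OC(C)C | intermediate
3 | methyl 2,4-diisopropoxy-5-methoxybenzoate | COC(=O)c1cc(OC)c(OC(C)C)cc1OC(C)C | intermediate
4 | 2,4-diisopropoxy-5-methoxybenzoic acid | OC(=O)c1cc(OC)c(OC(C)C)cc1OC(C)C | intermediate
5 | lithium 2-lithio-4,6-diisopropoxy-3-methoxybenzoate | [Li]OC(=O)c1c([Li])c(OC)c(OC(C)C)cc1OC(C)C | intermediate
6 | 2-bromo-4,6-diisopropoxy-3-methoxybenzoic acid | OC(=O)c1c(Br)c(OC)c(OC(C)C)cc1OC(C)C | intermediate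
7 | 1-(2-hydroxy-4,5-dimethoxyphenyl)ethan-1-one | CC(=O)c1cc(OC)c(OC)cc1O | starting material
8 | 1-(2-isopropoxy-4,5-dimethoxyphenyl)ethan-1-one | CC(=O)c1cc(OC)c(OC)cc1OC(C)C | intermediate
9 | 2-bromo-4,6-diisopropoxy-3-methoxybenzoyl chloride | ClC(=O)c1c(Br)c(OC)c(OC(C)C)cc1OC(C)C | intermediate
10 | lithium 1-(2-isopropoxy-4,5-dimethoxyphenyl)ethen-1-olate | [Li]OC(=C)c1cc(OC)c(OC)cc1OC(C)C | intermediate
11 | 1-(2-bromo-4,6-diisopropoxy-3-methoxyphenyl)-3-(2-isopropoxy-4,5-dimethoxyphenyl)propane-1,3-dione | COc1c(OC(C)C)cc(OC(C)C)c(C(=O)CC(=O)c2cc(OC)c(OC)cc2OC(C)C)c1Br | intermediate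
12 | 5,7-diisopropoxy-2-(2-isopropoxy-4,5-dimethoxyphenyl)-8-methoxy-4H-chromen-4-one | COc1c(OC(C)C)cc(OC(C)C)c2c1oc(-c1cc(OC)c(OC)cc1OC(C)C)cc2=O | intermediate
13 | 5,7-dihydroxy-2-(2-hydroxy-4,5-dimethoxyphenyl)-8-methoxy-4H-chromen-4-one | COc1cc(O)c(-c2cc(=O)c3c(O)cc(O)c(OC)c3o2)cc1OC | target

## Step count and risks

Total step count: 7. Longest linear sequence: 6 steps (steps 1, 2, 3, 5, 6, 7 from **1**); step 4 prepares the ring B partner.

**Step 6 (key step).** The most likely failure is slow insertion of copper into the C8a–Br bond, which is flanked by the C8 methoxy group and the twisted C4 acyl group and sits on an electron-rich ring. At 110 °C in carbonate, retro-Claisen cleavage of the diketone or reductive loss of bromine could then overtake ring closure. The fallback changes the electrophile and sets out from **4** through its dianion **5**. Quenching **5** with I2 would give 2-iodo-4,6-diisopropoxy-3-methoxybenzoic acid F1. Oxalyl chloride would convert it into 2-iodo-4,6-diisopropoxy-3-methoxybenzoyl chloride F2. Acylation of enolate **10** with F2 would give 1-(2-iodo-4,6-diisopropoxy-3-methoxyphenyl)-3-(2-isopropoxy-4,5-dimethoxyphenyl)propane-1,3-dione F3. The aryl iodide should undergo the same CuI/K2CO3 closure at 60–80 °C, where cleavage of the diketone is much slower, and the route is rejoined at **12**.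

**Step 3.** The risk is metalation at the C–H between the two isopropoxy groups competing with metalation next to the carboxylate, or addition of s-BuLi to the carboxylate. Either would erode the yield or give a regioisomeric bromide. The fallback sets out from **4** and blocks the rival site. Metalation with n-BuLi/KOtBu, a base combination that steers away from the carboxylate towards the most acidic alkoxy-flanked C–H, followed by Me3SiCl, would give 2,4-diisopropoxy-5-methoxy-3-(trimethylsilyl)benzoic acid F4. Its only remaining ring C–H is then metalated with s-BuLi/TMEDA and brominated to give 2-bromo-4,6-diisopropoxy-3-methoxy-5-(trimethylsilyl)benzoic acid F5. Protodesilylation with CF3CO2H in CH2Cl2, fast at a carbon flanked by two alkoxy groups, returns to **6**.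

**Step 5.** The acid chloride **9** has two ortho substituents, so attack at its carbonyl may be slow, and O-acylation of the enolate or a second acylation of the product may intervene. The fallback reverses the roles of the two halves and sets out from **9** and **8**. Me2CuLi at −78 °C would convert **9** into 1-(2-bromo-4,6-diisopropoxy-3-methoxyphenyl)ethan-1-one F6. Haloform oxidation of **8** (NaOCl, aq NaOH, dioxane) would give 2-isopropoxy-4,5-dimethoxybenzoic acid F7, and oxalyl chloride would give 2-isopropoxy-4,5-dimethoxybenzoyl chloride F8. The lithium enolate of F6 (LiN(SiMe3)2, THF, −78 °C) would then be acylated by the much less hindered F8, returning to **11**.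

**Step 2.** On this electron-rich bromide with an ortho isopropoxy group, reductive loss of bromine can compete with methoxylation and would give material lacking the C8 oxygen. The fallback installs the oxygen through boron and sets out from **2**. Miyaura borylation (B2pin2, Pd(dppf)Cl2, KOAc, dioxane, 90 °C) would give isopropyl 2,4-diisopropoxy-5-(4,4,5,5-tetramethyl-1,3,2-dioxaborolan-2-yl)benzoate F9. Oxidation with NaBO3 in aqueous THF would give isopropyl 5-hydroxy-2,4-diisopropoxybenzoate F10. Methylation (MeI, K2CO3, acetone) would give isopropyl 2,4-diisopropoxy-5-methoxybenzoate F11, and saponification with aq NaOH returns to **4**.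

## Further compounds

F1 | step 6 | 2-iodo-4,6-diisopropoxy-3-methoxybenzoic acid | OC(=O)c1c(I)c(OC)c(OC(C)C)cc1OC(C)C
F2 | step 6 | 2-iodo-4,6-diisopropoxy-3-methoxybenzoyl chloride | ClC(=O)c1c(I)c(OC)c(OC(C)C)cc1OC(C)C
F3 | step 6 | 1-(2-iodo-4,6-diisopropoxy-3-methoxyphenyl)-3-(2-isopropoxy-4,5-dimethoxyphenyl)propane-1,3-dione | COc1c(OC(C)C)cc(OC(C)C)c(C(=O)CC(=O)c2cc(OC)c(OC)cc2OC(C)C)c1I
F4 | step 3 | 2,4-diisopropoxy-5-methoxy-3-(trimethylsilyl)benzoic acid | COc1cc(C(=O)O)c(OC(C)C)c([Si](C)(C)C)c1OC(C)C
F5 | step 3 | 2-bromo-4,6-diisopropoxy-3-methoxy-5-(trimethylsilyl)benzoic acid | COc1c(Br)c(C(=O)O)c(OC(C)C)c([Si](C)(C)C)c1OC(C)C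
F6 | step 5 | 1-(2-bromo-4,6-diisopropoxy-3-methoxyphenyl)ethan-1-one | CC(=O)c1c(Br)c(OC)c(OC(C)C)cc1OC(C)C
F7 | step 5 | 2-isopropoxy-4,5-dimethoxybenzoic acid | OC(=O)c1cc(OC)c(OC)cc1OC(C)C
F8 | step 5 | 2-isopropoxy-4,5-dimethoxybenzoyl chloride | ClC(=O)c1cc(OC)c(OC)cc1OC(C)C
F9 | step 2 | isopropyl 2,4-diisopropoxy-5-(4,4,5,5-tetramethyl-1,3,2-dioxaborolan-2-yl)benzoate | CC(C)OC(=O)c1cc(B2OC(C)(C)C(C)(C)O2)c(OC(C)C)cc1OC(C)C
F10 | step 2 | isopropyl 5-hydroxy-2,4-diisopropoxybenzoate | CC(C)OC(=O)c1cc(O)c(OC(C)C)cc1OC(C)C
F11 | step 2 | isopropyl 2,4-diisopropoxy-5-methoxybenzoate | CC(C)OC(=O)c1cc(OC)c(OC(C)C)cc1OC(C)C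
A1 | alternative 1 | bis(benzyloxy)trimethoxy-6H,7H-chromeno[4,3-b]chromene-6,7-dione (lactone bridging the 2'-oxygen and the C3 carboxyl of the benzyl-protected flavone) | COc1cc2oc(=O)c3c(=O)c4c(OCc5ccccc5)cc(OCc5ccccc5)c(OC)c4oc3c2cc1OC
A2 | alternative 1 | 3,4-dimethoxyphenyl 5,7-bis(benzyloxy)-8-methoxy-4-oxo-4H-chromene-3-carboxylate | COc1ccc(OC(=O)c2coc3c(OC)c(OCc4ccccc4)cc(OCc4ccccc4)c3c2=O)cc1OC
A3 | alternative 2 | 5,7-bis(benzyloxy)-2-(2-hydroxy-4,5-dimethoxyphenyl)-8-methoxy-4H-chromen-4-one | COc1cc(O)c(-c2cc(=O)c3c(OCc4ccccc4)cc(OCc4ccccc4)c(OC)c3o2)cc1OC
A4 | alternative 2 | 5,7-bis(benzyloxy)-2-ethynyl-8-methoxy-4H-chromen-4-one | C#Cc1cc(=O)c2c(OCc3ccccc3)cc(OCc3ccccc3)c(OC)c2o1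
A5 | alternative 2 | pentacarbonyl[methoxy(1-methoxyethenyl)carbene]chromium | COC(=C)C(OC)=[Cr](=C=O)(=C=O)(=C=O)(=C=O)=C=O
A6 | alternative 3 | 5-hydroxy-7-isopropoxy-2-(2-isopropoxy-4,5-dimethoxyphenyl)-8-methoxy-4H-chromen-4-one | COc1c(OC(C)C)cc(O)c2c1oc(-c1cc(OC)c(OC)cc1OC(C)C)cc2=O
A7 | alternative 3 | 3-isopropoxy-4-methoxy-4-[6-(2-isopropoxy-4,5-dimethoxyphenyl)-4-oxo-4H-pyran-2-yl]cyclobut-2-en-1-one | COC1(c2cc(=O)cc(-c3cc(OC)c(OC)cc3OC(C)C)o2)C(=O)C=C1OC(C)C
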